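**Retrosynthetic overview**
1. Endgame: 33 ⇐ tert-butyl ester 32 (acid-only unmasking, so the C19 acetate never meets hydroxide) ⇐ C3 ketone 29 (2-OH by enolate oxidation, 3-OH by axial-selective reduction) ⇐ enol ether 25 (C4 made quaternary by cyclopropanation/ring opening, new C18 anti to C20).
2. Key disconnection: retro-[4+2] of ring A of 23 across C1–C2 and C5–C10 gives the acyclic tetraenal 22. Its chain C6–C9 is the tether, so ring B (tether ring) and ring A (cycloadduct ring) form together in step 12; no ring exists before.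
3. Enabling feature: ring A (C1–C2–C3–C4–C5–C10) has oxygen at C3 next to quaternary C4 and shares the fusion bond C5–C10 with ring B, whose quaternary C10 carries a one-carbon substituent (C20). C3–O/C4 map onto a 2-methoxy-3-(silyloxymethyl)diene C2=C3–C4=C5, C20 as CHO activates the C1=C10 dienophile, and the Z-C7=C8 bond of ring B already sits in the tether.
4. 22 ⇐ allylic alcohol 21 ⇐ ester 20, made by Cu-catalysed enantioselective SN2′ union (sets C9) of alkenyl iodide 17 (C2–C8, C17, C19) with allylic bromide 7 (C1, C9–C16, C20).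
5. 7 ⇐ (R)-citronellic acid (C13) + methyl acrylate; 17 ⇐ 3-silyloxypropanal by Z-selective iodo-olefination, Wittig reaction and ester methylenation.

Key step: step 12

Remark: labdane numbering is used for all compounds; α is the decalin face that carries C20 (with C19 and C11), β the opposite face (H-5, H-9, C18, 2-OH, 3-OH). Commercial (R)-(+)-citronellic acid is assumed as the source of C13.

**Route**

Step 1
Reactants: 1 (R)-(+)-citronellic acid
Product: 2 tert-butyl (3R)-3,7-dimethyloct-6-enoate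
Conditions: tert-butyl 2,2,2-trichloroacetimidate (2 equiv), BF3·OEt2 (cat.), cyclohexane/CH2Cl2, rt
Reagents that add atoms: tert-butyl 2,2,2-trichloroacetimidate, CC(C)(C)OC(=N)C(Cl)(Cl)Cl
Why: Acid-catalysed imidate esterification installs an ester that is later cleaved by acid alone, and C13 (R) is not touched.

Step 2
Reactants: 2 tert-butyl (3R)-3,7-dimethyloct-6-enoate
Product: 4 tert-butyl (3R)-3-methyl-6-oxohexanoate, via ozonide 3 (not isolated)
Conditions: O3, CH2Cl2, −78 °C; then PPh3, −78 °C → rt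
Reagents that add atoms: ozone, [O-][O+]=O
Why: Ozonolysis with reductive work-up cleaves the trisubstituted alkene to the aldehyde whose carbon becomes C9, while the ester and C13 are inert.

Step 3
Reactants: 4 tert-butyl (3R)-3-methyl-6-oxohexanoate; 5 methyl acrylate
Product: 6 8-tert-butyl 1-methyl (6R)-3-hydroxy-6-methyl-2-methylideneoctanedioate (C3 epimers)
Conditions: DABCO (0.5 equiv), methyl acrylate (3 equiv), MeOH (2 equiv), rt
Reagents that add atoms: none
Why: The Morita–Baylis–Hillman reaction joins C10 (with C1 as methylene and C20 as ester) to C9; the carbinol configuration is irrelevant because C9 becomes sp2 in step 4.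

Step 4
Reactants: 6 8-tert-butyl 1-methyl (6R)-3-hydroxy-6-methyl-2-methylideneoctanedioate
Product: 7 8-tert-butyl 1-methyl (2Z,6R)-2-(bromomethyl)-6-methyloct-2-enedioate
Conditions: NBS (1.3 equiv), Me2S (1.4 equiv), CH2Cl2, 0 °C → rt
Reagents that add atoms: N-bromosuccinimide, O=C1CCC(=O)N1Br
Why: Corey–Kim-type activation of the alcohol and SN2′ attack of bromide should give the (Z)-2-(bromomethyl)enoate, the electrophile for the coupling in step 10.

Step 5
Reactants: 8 3-[(tert-butyldimethylsilyl)oxy]propanal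
Product: 9 tert-butyl{[(3Z)-4-iodopent-3-en-1-yl]oxy}dimethylsilane
Conditions: [Ph3PEt]I, n-BuLi, THF, 0 °C; added to I2, −78 °C; NaHMDS, −20 °C; then 8, −78 °C → rt
Reagents that add atoms: ethyltriphenylphosphonium iodide, CC[P+](c1ccccc1)(c1ccccc1)c1ccccc1.[I-]; iodine, II
Why: The Stork–Zhao-type Wittig olefination with the α-iodo ylide should give the (Z)-2-iodoalkene, fixing the geometry that lets C7=C8 lie inside ring B.

Step 6
Reactants: 9 tert-butyl{[(3Z)-4-iodopent-3-en-1-yl]oxy}dimethylsilane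
Product: 10 (3Z)-4-iodopent-3-en-1-ol
Conditions: PPTS (0.2 equiv), MeOH, 40 °C
Reagents that add atoms: none
Why: Acid-catalysed methanolysis removes the primary TBS ether and leaves the vinyl iodide intact.

Step 7
Reactants: 11 methyl (triphenylphosphoranylidene)acetate; 12 (chloromethoxy)triisopropylsilane
Product: 14 methyl 2-(triphenylphosphoranylidene)-3-[(triisopropylsilyl)oxy]propanoate, via phosphonium chloride 13 (not isolated)
Conditions: 11 (2 equiv), CH2Cl2, 0 °C → rt (second equivalent of 11 as base)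
Reagents that add atoms: none
Why: C-Alkylation of the ester-stabilised ylide by the chloromethyl silyl ether and transylidation give the ylide that carries C3, C4 and C19.

Step 8
Reactants: 10 (3Z)-4-iodopent-3-en-1-ol; 14 methyl 2-(triphenylphosphoranylidene)-3-[(triisopropylsilyl)oxy]propanoate
Product: 16 methyl (2E,5Z)-6-iodo-2-{[(triisopropylsilyl)oxy]methyl}hepta-2,5-dienoate, via aldehyde 15 (not isolated)
Conditions: Dess–Martin periodinane (1.1 equiv), CH2Cl2, 0 °C; then 14 (1.2 equiv), rt
Reagents that add atoms: none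
Why: Dess–Martin oxidation and immediate Wittig olefination of the sensitive β,γ-unsaturated aldehyde with the α-substituted stabilised ylide should give the (E)-enoate (ester trans to C6), so that C6 sits "outside" on the later diene.

Step 9
Reactants: 16 methyl (2E,5Z)-6-iodo-2-{[(triisopropylsilyl)oxy]methyl}hepta-2,5-dienoate
Product: 17 (3E,6Z)-7-iodo-2-methoxy-3-{[(triisopropylsilyl)oxy]methyl}octa-1,3,6-triene
Conditions: Cp2TiMe2 (2.5 equiv), toluene, 65 °C, dark
Reagents that add atoms: dimethyltitanocene, [CH3-].[CH3-].[Ti+4].c1cc[cH-]c1.c1cc[cH-]c1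
Why: Petasis methylenation of the only ester turns C3=O into the C3(OMe)=C2H2 enol ether, i.e. the 2-methoxy-1,3-diene, without touching the alkene geometries.

Step 10
Reactants: 17 (3E,6Z)-7-iodo-2-methoxy-3-{[(triisopropylsilyl)oxy]methyl}octa-1,3,6-triene; 7 8-tert-butyl 1-methyl (2Z,6R)-2-(bromomethyl)-6-methyloct-2-enedioate
Product: 20 8-tert-butyl 1-methyl (3R,6R)-3-[(2Z,5E)-7-methoxy-6-{[(triisopropylsilyl)oxy]methyl}octa-2,5,7-trien-2-yl]-6-methyl-2-methylideneoctanedioate, via alkenyllithium 18 (not isolated), via alkenylalane 19 (not isolated)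
Conditions: t-BuLi (2 equiv), Et2O, −78 °C; i-Bu2AlCl (1 equiv), −78 → 0 °C; then 7, CuCl2·2H2O (2 mol %), chiral sulfonate-bearing imidazolinium NHC precursor (2.5 mol %), THF, −30 °C
Reagents that add atoms: none
Why: In this Cu-catalysed enantioselective SN2′ allylic substitution the chiral NHC–Cu–alkenyl species adds to C9 with loss of bromide from C1 and retention of the Z-alkenyl geometry; the catalyst enantiomer is chosen for 9R (C13 is too remote to interfere) and the 2-methylene ester forms directly.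

Step 11
Reactants: 20 8-tert-butyl 1-methyl (3R,6R)-3-[(2Z,5E)-7-methoxy-6-{[(triisopropylsilyl)oxy]methyl}octa-2,5,7-trien-2-yl]-6-methyl-2-methylideneoctanedioate
Product: 21 tert-butyl (3R,6R,7Z,10E)-6-(3-hydroxyprop-1-en-2-yl)-12-methoxy-3,7-dimethyl-11-{[(triisopropylsilyl)oxy]methyl}trideca-7,10,12-trienoate
Conditions: DIBAL-H (2.3 equiv), CH2Cl2, −78 °C; Rochelle salt
Reagents that add atoms: none
Why: 1,2-Reduction of the methyl 2-alkylacrylate by DIBAL-H gives the 2-methylene allylic alcohol, while the hindered tert-butyl ester and the enol ether should survive at −78 °C.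

Step 12
Reactants: 21 tert-butyl (3R,6R,7Z,10E)-6-(3-hydroxyprop-1-en-2-yl)-12-methoxy-3,7-dimethyl-11-{[(triisopropylsilyl)oxy]methyl}trideca-7,10,12-trienoate
Product: 23 tert-butyl 3-methoxy-20-oxo-19-[(triisopropylsilyl)oxy]-18-norlabda-3,7-dien-15-oate (trans-fused; 5β-H; 9β-H; 10α-CHO; 13R), via enal 22 (not isolated)
Conditions: MnO2 (20 equiv), CH2Cl2, 0 °C → rt, filtration; then Me2AlCl (0.3 equiv), CH2Cl2, −78 → −30 °C
Reagents that add atoms: none
Why: MnO2 oxidises the allylic alcohol to the 2-substituted acrolein 22, whose Lewis-acid-activated C1=C10 bond then undergoes a concerted, asynchronous normal-demand [4+2] cycloaddition with the electron-rich 2-methoxydiene C2=C3–C4=C5 (intramolecular Diels–Alder reaction). The closest known reaction type is the intramolecular Diels–Alder reaction of 1,7,9-decatrienes whose dienophile bears its activating carbonyl group on the tethered carbon, and of 2-alkoxy- or 2-siloxydienes with enals. Ring A is closed by the cycloaddition itself in the fused mode (C1–C2 and C5–C10 form together, nucleophilic diene terminus C2 meeting electrophilic C1), and ring B is closed in the same event as the six-membered tether ring C5–C6–C7=C8–C9–C10. C10 and C5 should arise trans to each other from the endo-formyl transition state (formyl under the diene, tether exo, C6 outside on the E-configured C4=C5 bond), and their absolute sense is set by C9, whose side chain takes the pseudo-equatorial position anti to the forming C5–C10 bond (least A1,3 strain with the C1 methylene), which places C20 and C11 on the same face. The step needs endo selectivity, π-facial selectivity and fused rather than bridged regiochemistry; these are secured by Lewis-acid catalysis at low temperature, by the C9 stereocentre with the rigid Z-C7=C8 tether, and by the four-atom tether together with the matched polarity of diene and dienophile.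

Step 13
Reactants: 23 tert-butyl 3-methoxy-20-oxo-19-[(triisopropylsilyl)oxy]-18-norlabda-3,7-dien-15-oate
Product: 25 tert-butyl 3-methoxy-19-[(triisopropylsilyl)oxy]-18-norlabda-3,7-dien-15-oate (5β-H; 9β-H; 10α-CH3; 13R), via N-silylhydrazone 24 (not isolated)
Conditions: TBSNHNHTBS (1.2 equiv), Sc(OTf)3 (1 mol %), CH2Cl2, rt; then KOt-Bu (0.5 equiv), t-BuOH, DMSO, rt
Reagents that add atoms: none
Why: Wolff–Kishner reduction in its mild N-silylhydrazone variant turns the angular formyl group into the C20 methyl group; no stereocentre is involved and the base-stable enol ether, TIPS ether and tert-butyl ester should survive.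

Step 14
Reactants: 25 tert-butyl 3-methoxy-19-[(triisopropylsilyl)oxy]-18-norlabda-3,7-dien-15-oate
Product: 26 tert-butyl 3α-methoxy-19-[(triisopropylsilyl)oxy]-3β,18-cyclolabd-7-en-15-oate (C18 methylene β)
Conditions: Et2Zn (3 equiv), CH2I2 (3 equiv), CH2Cl2, 0 °C → rt
Reagents that add atoms: diiodomethane, ICI
Why: Simmons–Smith (Furukawa) cyclopropanation of the electron-rich enol ether should occur on the β face, anti to the axial C20 methyl group, so the new carbon (future C18) is β at C4 and C19 becomes the axial α substituent; the hindered Δ7 alkene is much less reactive.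

Step 15
Reactants: 26 tert-butyl 3α-methoxy-19-[(triisopropylsilyl)oxy]-3β,18-cyclolabd-7-en-15-oate
Product: 28 tert-butyl 19-hydroxy-3-oxolabd-7-en-15-oate, via ketone 27 (not isolated)
Conditions: TsOH·H2O (0.3 equiv), THF/H2O (10:1), 40 °C; then HF·pyridine, THF, 0 °C → rt
Reagents that add atoms: water, O
Why: Acid-induced ring opening of the alkoxycyclopropane (protonation at the CH2 carbon, hydrolysis of the oxocarbenium ion) converts the cyclopropane into the C18 methyl group and the C3 ketone with C4 as set in step 14, and fluoride then cleaves the TIPS ether.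

Step 16
Reactants: 28 tert-butyl 19-hydroxy-3-oxolabd-7-en-15-oate
Product: 29 tert-butyl 19-acetoxy-3-oxolabd-7-en-15-oate
Conditions: Ac2O (2 equiv), pyridine, DMAP (5 mol %), CH2Cl2, 0 °C → rt
Reagents that add atoms: acetic anhydride, CC(=O)OC(C)=O
Why: DMAP-catalysed acylation of the neopentyl primary alcohol; the β-acetoxy ketone cannot eliminate because C4 is quaternary.

Step 17
Reactants: 29 tert-butyl 19-acetoxy-3-oxolabd-7-en-15-oate
Product: 31 tert-butyl 19-acetoxy-2β-hydroxy-3-oxolabd-7-en-15-oate, via potassium enolate 30 (not isolated)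
Conditions: KHMDS (1.1 equiv), THF, −78 °C; then 3-phenyl-2-(phenylsulfonyl)oxaziridine (1.5 equiv), −78 °C; sat. aq. NH4Cl
Reagents that add atoms: 3-phenyl-2-(phenylsulfonyl)oxaziridine, O=S(=O)(N1OC1c1ccccc1)c1ccccc1
Why: Enolate hydroxylation with an N-sulfonyloxaziridine: C2 is the only enolisable position, and the oxidant should approach the Δ2 enolate from the β face because the α face is blocked by the syn-axial C19 and C20 groups, giving the equatorial 2β-OH (2S).

Step 18
Reactants: 31 tert-butyl 19-acetoxy-2β-hydroxy-3-oxolabd-7-en-15-oate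
Product: 32 tert-butyl 19-acetoxy-2β,3β-dihydroxylabd-7-en-15-oate
Conditions: L-Selectride (2.5 equiv), THF, −78 °C; sat. aq. NH4Cl at −78 °C
Reagents that add atoms: none
Why: Reduction with a bulky trialkylborohydride: hydride should be delivered along the equatorial trajectory from the α face, giving the axial 3β-alcohol (3R) cis to the 2-OH, as is usual for 4,4-disubstituted 3-ketones; esters are not reduced at −78 °C.

Step 19
Reactants: 32 tert-butyl 19-acetoxy-2β,3β-dihydroxylabd-7-en-15-oate
Product: 33 (2S,3R,4R,5S,9R,10S,13R)-19-acetoxy-2,3-dihydroxylabd-7-en-15-oic acid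
Conditions: TFA/CH2Cl2 (1:4), 0 °C
Reagents that add atoms: none
Why: Acidolysis of the tert-butyl ester (alkyl–oxygen cleavage) frees the C15 acid without hydroxide, so the C19 acetate and the diol should remain in place.

**Compound list**
1 | (R)-(+)-citronellic acid, (3R)-3,7-dimethyloct-6-enoic acid | CC(C)=CCC[C@@H](C)CC(=O)O | starting material
2 | tert-butyl (3R)-3,7-dimethyloct-6-enoate | CC(C)=CCC[C@@H](C)CC(=O)OC(C)(C)C | intermediate
3 | ozonide of 2, tert-butyl (3R)-5-(5,5-dimethyl-1,2,4-trioxolan-3-yl)-3-methylpentanoate | CC1(C)OC(CC[C@@H](C)CC(=O)OC(C)(C)C)OO1 | intermediate (not isolated)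
4 | tert-butyl (3R)-3-methyl-6-oxohexanoate | O=CCC[C@@H](C)CC(=O)OC(C)(C)C | intermediate
5 | methyl acrylate | C=CC(=O)OC | starting material
6 | 8-tert-butyl 1-methyl (6R)-3-hydroxy-6-methyl-2-methylideneoctanedioate (C3 epimers) | C=C(C(=O)OC)C(O)CC[C@@H](C)CC(=O)OC(C)(C)C | intermediate
7 | 8-tert-butyl 1-methyl (2Z,6R)-2-(bromomethyl)-6-methyloct-2-enedioate | BrC/C(C(=O)OC)=C\CC[C@@H](C)CC(=O)OC(C)(C)C | intermediate
8 | 3-[(tert-butyldimethylsilyl)oxy]propanal | O=CCCO[Si](C)(C)C(C)(C)C | starting material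
9 | tert-butyl{[(3Z)-4-iodopent-3-en-1-yl]oxy}dimethylsilane | C/C(I)=C/CCO[Si](C)(C)C(C)(C)C | intermediate
10 | (3Z)-4-iodopent-3-en-1-ol | C/C(I)=C/CCO | intermediate
11 | methyl (triphenylphosphoranylidene)acetate | COC(=O)C=P(c1ccccc1)(c1ccccc1)c1ccccc1 | starting material
12 | (chloromethoxy)triisopropylsilane | ClCO[Si](C(C)C)(C(C)C)C(C)C | starting material
13 | {1-methoxy-1-oxo-3-[(triisopropylsilyl)oxy]propan-2-yl}triphenylphosphonium chloride | COC(=O)C(CO[Si](C(C)C)(C(C)C)C(C)C)[P+](c1ccccc1)(c1ccccc1)c1ccccc1.[Cl-] | intermediate (not isolated)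
14 | methyl 2-(triphenylphosphoranylidene)-3-[(triisopropylsilyl)oxy]propanoate | COC(=O)C(CO[Si](C(C)C)(C(C)C)C(C)C)=P(c1ccccc1)(c1ccccc1)c1ccccc1 | intermediate
15 | (3Z)-4-iodopent-3-enal | C/C(I)=C/CC=O | intermediate (not isolated)
16 | methyl (2E,5Z)-6-iodo-2-{[(triisopropylsilyl)oxy]methyl}hepta-2,5-dienoate | COC(=O)/C(CO[Si](C(C)C)(C(C)C)C(C)C)=C/C/C=C(/C)I | intermediate
17 | (3E,6Z)-7-iodo-2-methoxy-3-{[(triisopropylsilyl)oxy]methyl}octa-1,3,6-triene | C=C(OC)/C(CO[Si](C(C)C)(C(C)C)C(C)C)=C/C/C=C(/C)I | intermediate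
18 | alkenyllithium from 17 (Li in place of I) | C=C(OC)/C(CO[Si](C(C)C)(C(C)C)C(C)C)=C/C/C=C(/C)[Li] | intermediate (not isolated)
19 | alkenyl(diisobutyl)alane from 18 | C=C(OC)/C(CO[Si](C(C)C)(C(C)C)C(C)C)=C/C/C=C(/C)[Al](CC(C)C)CC(C)C | intermediate (not isolated)
20 | 8-tert-butyl 1-methyl (3R,6R)-3-[(2Z,5E)-7-methoxy-6-{[(triisopropylsilyl)oxy]methyl}octa-2,5,7-trien-2-yl]-6-methyl-2-methylideneoctanedioate | C=C(C(=O)OC)[C@H](CC[C@@H](C)CC(=O)OC(C)(C)C)/C(C)=C\C/C=C(CO[Si](C(C)C)(C(C)C)C(C)C)/C(OC)=C | intermediate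
21 | tert-butyl (3R,6R,7Z,10E)-6-(3-hydroxyprop-1-en-2-yl)-12-methoxy-3,7-dimethyl-11-{[(triisopropylsilyl)oxy]methyl}trideca-7,10,12-trienoate | C=C(CO)[C@H](CC[C@@H](C)CC(=O)OC(C)(C)C)/C(C)=C\C/C=C(CO[Si](C(C)C)(C(C)C)C(C)C)/C(OC)=C | intermediate
22 | tert-butyl (3R,6R,7Z,10E)-12-methoxy-3,7-dimethyl-6-(3-oxoprop-1-en-2-yl)-11-{[(triisopropylsilyl)oxy]methyl}trideca-7,10,12-trienoate | C=C(C=O)[C@H](CC[C@@H](C)CC(=O)OC(C)(C)C)/C(C)=C\C/C=C(CO[Si](C(C)C)(C(C)C)C(C)C)/C(OC)=C | intermediate (not isolated)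
23 | tert-butyl 3-methoxy-20-oxo-19-[(triisopropylsilyl)oxy]-18-norlabda-3,7-dien-15-oate (trans-fused; 5β-H; 9β-H; 10α-CHO; 13R) | CC(C)[Si](OCC1=C(OC)CC[C@@]2(C=O)[C@H](CC[C@@H](C)CC(=O)OC(C)(C)C)C(C)=CC[C@H]12)(C(C)C)C(C)C | intermediate
24 | N-(tert-butyldimethylsilyl)hydrazone of 23 at C20 | CC(C)[Si](OCC1=C(OC)CC[C@@]2(C=NN[Si](C)(C)C(C)(C)C)[C@H](CC[C@@H](C)CC(=O)OC(C)(C)C)C(C)=CC[C@H]12)(C(C)C)C(C)C | intermediate (not isolated)
25 | tert-butyl 3-methoxy-19-[(triisopropylsilyl)oxy]-18-norlabda-3,7-dien-15-oate (5β-H; 9β-H; 10α-CH3; 13R) | CC(C)[Si](OCC1=C(OC)CC[C@@]2(C)[C@H](CC[C@@H](C)CC(=O)OC(C)(C)C)C(C)=CC[C@H]12)(C(C)C)C(C)C | intermediate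
26 | tert-butyl 3α-methoxy-19-[(triisopropylsilyl)oxy]-3β,18-cyclolabd-7-en-15-oate (cyclopropane CH2 on the β face) | CC(C)[Si](OC[C@@]12C[C@@]2(OC)CC[C@@]3(C)[C@H](CC[C@@H](C)CC(=O)OC(C)(C)C)C(C)=CC[C@H]13)(C(C)C)C(C)C | intermediate
27 | tert-butyl 3-oxo-19-[(triisopropylsilyl)oxy]labd-7-en-15-oate (C18 β; C19 α) | CC(C)[Si](OC[C@@]1(C)[C@H]2CC=C(C)[C@@H](CC[C@@H](C)CC(=O)OC(C)(C)C)[C@]2(C)CCC1=O)(C(C)C)C(C)C | intermediate (not isolated)
28 | tert-butyl 19-hydroxy-3-oxolabd-7-en-15-oate | OC[C@@]1(C)[C@H]2CC=C(C)[C@@H](CC[C@@H](C)CC(=O)OC(C)(C)C)[C@]2(C)CCC1=O | intermediate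
29 | tert-butyl 19-acetoxy-3-oxolabd-7-en-15-oate | CC(=O)OC[C@@]1(C)[C@H]2CC=C(C)[C@@H](CC[C@@H](C)CC(=O)OC(C)(C)C)[C@]2(C)CCC1=O | intermediate
30 | potassium Δ2-enolate of 29 | CC(=O)OC[C@@]1(C)[C@H]2CC=C(C)[C@@H](CC[C@@H](C)CC(=O)OC(C)(C)C)[C@]2(C)CC=C1[O-].[K+] | intermediate (not isolated)
31 | tert-butyl 19-acetoxy-2β-hydroxy-3-oxolabd-7-en-15-oate | CC(=O)OC[C@@]1(C)[C@H]2CC=C(C)[C@@H](CC[C@@H](C)CC(=O)OC(C)(C)C)[C@]2(C)C[C@H](O)C1=O | intermediate
32 | tert-butyl 19-acetoxy-2β,3β-dihydroxylabd-7-en-15-oate | CC(=O)OC[C@@]1(C)[C@H]2CC=C(C)[C@@H](CC[C@@H](C)CC(=O)OC(C)(C)C)[C@]2(C)C[C@H](O)[C@@H]1O | intermediate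
33 | (2S,3R,4R,5S,9R,10S,13R)-19-acetoxy-2,3-dihydroxylabd-7-en-15-oic acid | CC(=O)OC[C@@]1(C)[C@H]2CC=C(C)[C@@H](CC[C@@H](C)CC(=O)O)[C@]2(C)C[C@H](O)[C@@H]1O | target

**Step count and risks**

Total step count: 19. Longest linear sequence: 14 steps (8 → 33 through steps 5, 6, 8–19; equally 1 → 33 through steps 1–4 and 10–19).

Steps most likely to fail:

1. Step 12 (key step). The endo preference may erode, for example if the Lewis acid is tied up by the ester and ether oxygens or the enal cyclises thermally before cooling; this would show as partial cis ring fusion at C5. The fallback corrects C5 after the cycloaddition instead of relying on the transition state. It sets out from 25, carried through step 13 as the mixture of C5 epimers. Oxidation of the enol ether with DDQ (CH2Cl2/H2O, 0 °C) should give tert-butyl 3-oxo-19-[(triisopropylsilyl)oxy]-18-norlabda-4,7-dien-15-oate F1, in which C5 is no longer a stereocentre. Birch-type reductive methylation (Li, NH3/THF, −78 °C; then MeI) should then give the trans ring fusion and place the new methyl group anti to C20. This returns to the route at 27, which is treated with HF·pyridine as in the second stage of step 15.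

2. Step 10. Catalyst control of the π-face at C9 may be incomplete with the hindered Z-trisubstituted alkenyl group, or attack may drift to C1 (SN2). The fallback uses auxiliary control and sets out from 4 and 18.
   - Doebner–Knoevenagel condensation of 4 with malonic acid (pyridine, piperidine) should give (2E,6R)-8-(tert-butoxy)-6-methyl-8-oxooct-2-enoic acid F2.
   - Mixed-anhydride acylation (PivCl, Et3N, LiCl) of (R)-4-benzyl-2-oxazolidinone gives tert-butyl (3R,6E)-8-[(4R)-4-benzyl-2-oxo-1,3-oxazolidin-3-yl]-3-methyl-8-oxooct-6-enoate F3.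
   - Alkenyllithium 18 is converted with MgBr2·OEt2 into the alkenylmagnesium bromide F4. With CuBr·SMe2 (20 mol %) this should add to the chelated imide F3 anti to the benzyl group, giving the bromomagnesium enolate F5 with C9 in the S configuration.
   - F5 is trapped in the flask with monomeric formaldehyde to give the α-hydroxymethyl imide F6.
   - MsCl/Et3N followed by DBU gives the 2-methylene imide F7.
   - MeOMgBr (MeOH/CH2Cl2, 0 °C) exchanges the auxiliary for the methyl ester and returns to the route at 20.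

3. Step 17. While the free potassium enolate waits for the oxidant, the C19 acetate may migrate to the enolate oxygen or be attacked by C2. The fallback avoids a free enolate and sets out from 29. Deprotonation with LiHMDS in the presence of TMSCl (internal quench, THF, −78 °C) should give tert-butyl 19-acetoxy-3-[(trimethylsilyl)oxy]labda-2,7-dien-15-oate F8. Catalytic OsO4 with NMO (acetone/H2O, 0 °C) should oxidise this electron-rich enol ether from the β face much faster than the hindered Δ7 alkene, and collapse of the silylated ketol on work-up returns to the route at 31.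

**Further compounds**
F1 | step 12 | tert-butyl 3-oxo-19-[(triisopropylsilyl)oxy]-18-norlabda-4,7-dien-15-oate | CC(C)[Si](OCC1=C2CC=C(C)[C@@H](CC[C@@H](C)CC(=O)OC(C)(C)C)[C@]2(C)CCC1=O)(C(C)C)C(C)C
F2 | step 10 | (2E,6R)-8-(tert-butoxy)-6-methyl-8-oxooct-2-enoic acid | OC(=O)/C=C/CC[C@@H](C)CC(=O)OC(C)(C)C
F3 | step 10 | tert-butyl (3R,6E)-8-[(4R)-4-benzyl-2-oxo-1,3-oxazolidin-3-yl]-3-methyl-8-oxooct-6-enoate | O=C(/C=C/CC[C@@H](C)CC(=O)OC(C)(C)C)N1[C@H](Cc2ccccc2)COC1=O
F4 | step 10 | alkenylmagnesium bromide from 18 | C=C(OC)/C(CO[Si](C(C)C)(C(C)C)C(C)C)=C/C/C=C(/C)[Mg]Br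
F5 | step 10 | bromomagnesium enolate of the conjugate adduct (9S) | Br[Mg]OC(=C[C@H](CC[C@@H](C)CC(=O)OC(C)(C)C)/C(C)=C\C/C=C(CO[Si](C(C)C)(C(C)C)C(C)C)/C(OC)=C)N1[C@H](Cc2ccccc2)COC1=O
F6 | step 10 | α-hydroxymethyl imide (9S; C10 epimers) | OCC(C(=O)N1[C@H](Cc2ccccc2)COC1=O)[C@H](CC[C@@H](C)CC(=O)OC(C)(C)C)/C(C)=C\C/C=C(CO[Si](C(C)C)(C(C)C)C(C)C)/C(OC)=C
F7 | step 10 | 2-methylene imide (9R) | C=C(C(=O)N1[C@H](Cc2ccccc2)COC1=O)[C@H](CC[C@@H](C)CC(=O)OC(C)(C)C)/C(C)=C\C/C=C(CO[Si](C(C)C)(C(C)C)C(C)C)/C(OC)=C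
F8 | step 17 | tert-butyl 19-acetoxy-3-[(trimethylsilyl)oxy]labda-2,7-dien-15-oate | CC(=O)OC[C@@]1(C)[C@H]2CC=C(C)[C@@H](CC[C@@H](C)CC(=O)OC(C)(C)C)[C@]2(C)CC=C1O[Si](C)(C)C
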